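**Retrosynthetic overview**
1. C3–C6 and the C6 methyl come from 2-methylfuran (1), opened hydrolytically to keto-aldehyde 2; C1–C2 is added by Morita–Baylis–Hillman reaction with methyl acrylate (3) to give 4, then carbonate 5.
2. The O–O bond, C3 (S) and the 1,2-dioxane ring (the only ring formed) arise together: cinchona-catalysed allylic peroxidation of 5 with H2O2, the C6 ketone trapping the hydroperoxide as cyclic peroxy-hemiketal 6.
3. C6–C7 and C6 (R): axial alkynylation of the C6 peroxycarbenium ion from 6 with stannane 9 (β-cyclocitral 7 → enyne 8 → 9) gives 10.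
4. C2 (S) and saturation of C7–C8: one diimide reduction (acrylate and alkyne) gives 11.
5. The C9/C14 diketone is unveiled last by ozonolysis of the carried-through cyclohexene, giving the target 12.

Assumption: (DHQD)2PHAL is taken to give the 3S peroxide; if the sense is opposite, the pseudo-enantiomer (DHQ)2PHAL is used.

**Route**

Step 1
Reactants: 1, 2-methylfuran
Product: 2, 4-oxopentanal
Conditions: cat. H2SO4, AcOH/H2O, 60 °C
Reagents that add atoms: water, O
Why: Acid-catalysed hydrolytic ring-opening of the furan (dearomatisation of a latent 1,4-dicarbonyl) delivers the C3 aldehyde and the C6 methyl ketone; no stereocentre is formed.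

Step 2
Reactants: 2, 4-oxopentanal; 3, methyl acrylate
Product: 4, methyl 3-hydroxy-2-methylidene-6-oxoheptanoate (racemic)
Conditions: DABCO (0.5 equiv), 1,4-dioxane/H2O 1:1, rt, 3 d
Reagents that add atoms: none
Why: Morita–Baylis–Hillman reaction at the aldehyde only (the methyl ketone is inert to the DABCO–acrylate zwitterion); the racemic carbinol centre is erased in step 4.

Step 3
Reactants: 4, methyl 3-hydroxy-2-methylidene-6-oxoheptanoate
Product: 5, methyl 3-[(tert-butoxycarbonyl)oxy]-2-methylidene-6-oxoheptanoate (racemic)
Conditions: Boc2O, DMAP (cat.), CH2Cl2, 0 °C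
Reagents that add atoms: di-tert-butyl dicarbonate, CC(C)(C)OC(=O)OC(=O)OC(C)(C)C
Why: O-acylation gives the MBH carbonate, the standard leaving group for Lewis-base-catalysed SN2′/SN2′ allylic substitution.

Step 4
Reactants: 5, MBH carbonate
Product: 6, methyl 2-[(3S)-6-hydroxy-6-methyl-1,2-dioxan-3-yl]prop-2-enoate (mixture of C6 anomers)
Conditions: (DHQD)2PHAL (10 mol %), urea·H2O2 (3 equiv), 4 Å MS, toluene, 0 °C → rt
Reagents that add atoms: hydrogen peroxide, OO
Why: Proposed new method: the cinchona amine adds SN2′ to racemic 5 (loss of CO2/t-BuO⁻ erases the stereocentre), H2O2 (free, or as the perhydrate of the pendant C6 ketone, i.e. a tert-alkyl hydroperoxide) attacks C3 of the chiral allyl-ammonium ion on one face (enantioconvergent, sets C3 = S), and the hydroperoxide is trapped by the ketone as the six-membered peroxy-hemiketal; the closest known reaction type is the (DHQD)2PHAL-catalysed asymmetric allylic peroxidation of MBH carbonates with cumyl or tert-butyl hydroperoxide.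

Step 5
Reactants: 7, β-cyclocitral (2,6,6-trimethylcyclohex-1-ene-1-carbaldehyde)
Product: 8, 2-ethynyl-1,3,3-trimethylcyclohex-1-ene
Conditions: TMSCHN2, LDA, THF, −78 °C → rt
Reagents that add atoms: trimethylsilyldiazomethane, C[Si](C)(C)C=[N+]=[N-] (one carbon)
Why: Colvin (Seyferth–Gilbert-type) homologation of a non-enolisable aldehyde to the terminal alkyne via alkylidene carbene 1,2-H shift.

Step 6
Reactants: 8, 2-ethynyl-1,3,3-trimethylcyclohex-1-ene
Product: 9, tributyl[(2,6,6-trimethylcyclohex-1-en-1-yl)ethynyl]stannane
Conditions: n-BuLi, THF, −78 °C; then Bu3SnCl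
Reagents that add atoms: tributyltin chloride, CCCC[Sn](Cl)(CCCC)CCCC
Why: Acetylide stannylation gives a non-basic, non-reducing alkynyl donor suitable for a cationic coupling in the presence of a peroxide.

Step 7
Reactants: 6, peroxy-hemiketal; 9, alkynylstannane
Product: 10, methyl 2-[(3S,6R)-6-methyl-6-[(2,6,6-trimethylcyclohex-1-en-1-yl)ethynyl]-1,2-dioxan-3-yl]prop-2-enoate (3,6-cis: acrylate and alkynyl on the same face)
Conditions: TMSOTf (2.2 equiv), 2,6-di-tert-butyl-4-methylpyridine, CH2Cl2, −78 → −40 °C
Reagents that add atoms: none
Why: Proposed new method: TMSOTf ionises the hemiketal to the cyclic C6 peroxycarbenium ion, which the alkynylstannane attacks axially on the half-chair that keeps the C3 substituent pseudo-equatorial, giving alkynyl axial/CH3 equatorial, i.e. 1,4-cis to C3 (C6 = R); the closest known reaction types are Lewis-acid allylation and Mukaiyama reactions of peroxyketals via peroxycarbenium ions, and the 1,4-cis-selective additions to 4-alkyl-tetrahydropyranyl oxocarbenium ions.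

Step 8
Reactants: 10, alkynyl acrylate
Product: 11, methyl (2S)-2-[(3S,6S)-6-methyl-6-[2-(2,6,6-trimethylcyclohex-1-en-1-yl)ethyl]-1,2-dioxan-3-yl]propanoate (same spatial arrangement at C6 as 10; the descriptor changes only through CIP priorities)
Conditions: KO2C–N=N–CO2K (excess), AcOH, MeOH/CH2Cl2, 0 °C → rt, two cycles
Reagents that add atoms: none
Why: Diimide reduction (concerted syn H2 transfer) saturates the alkyne and the 1,1-disubstituted acrylate but leaves the O–O bond and the tetrasubstituted ring alkene; H is delivered to the acrylate face anti to ring C4 with the C3–O bond "inside" (Houk/Still–Barrish-type allylic model), giving the 2,3-anti (2S) isomer, with a moderate d.r. expected and the minor epimer removed by chromatography.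

Step 9
Reactants: 11, cyclohexene ester
Product: 12, Diacarperoxide B, methyl (2S)-2-[(3S,6R)-6-(4,4-dimethyl-3,8-dioxononyl)-6-methyl-1,2-dioxan-3-yl]propanoate
Conditions: O3, CH2Cl2/MeOH, −78 °C; then Me2S, −78 °C → rt
Reagents that add atoms: ozone, [O-][O+]=O
Why: Ozonolysis of the only remaining C=C (tetrasubstituted cyclohexene) gives the 1,6-diketone (C9 and C14 ketones); the dialkyl peroxide, ester and all three stereocentres are untouched, and Me2S does not reduce the O–O bond.

**Compound list**
1 | 2-methylfuran | Cc1ccco1 | starting material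
2 | 4-oxopentanal | CC(=O)CCC=O | intermediate
3 | methyl acrylate | C=CC(=O)OC | starting material
4 | methyl 3-hydroxy-2-methylidene-6-oxoheptanoate (racemic) | COC(=O)C(=C)C(O)CCC(C)=O | intermediate
5 | methyl 3-[(tert-butoxycarbonyl)oxy]-2-methylidene-6-oxoheptanoate (racemic) | COC(=O)C(=C)C(OC(=O)OC(C)(C)C)CCC(C)=O | intermediate
6 | methyl 2-[(3S)-6-hydroxy-6-methyl-1,2-dioxan-3-yl]prop-2-enoate (C6 anomers) | COC(=O)C(=C)[C@@H]1CCC(C)(O)OO1 | intermediate
7 | β-cyclocitral | CC1=C(C=O)C(C)(C)CCC1 | starting material
8 | 2-ethynyl-1,3,3-trimethylcyclohex-1-ene | C#CC1=C(C)CCCC1(C)C | intermediate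
9 | tributyl[(2,6,6-trimethylcyclohex-1-en-1-yl)ethynyl]stannane | CCCC[Sn](CCCC)(CCCC)C#CC1=C(C)CCCC1(C)C | intermediate
10 | methyl 2-[(3S,6R)-6-methyl-6-[(2,6,6-trimethylcyclohex-1-en-1-yl)ethynyl]-1,2-dioxan-3-yl]prop-2-enoate | COC(=O)C(=C)[C@@H]1CC[C@](C)(C#CC2=C(C)CCCC2(C)C)OO1 | intermediate
11 | methyl (2S)-2-[(3S,6S)-6-methyl-6-[2-(2,6,6-trimethylcyclohex-1-en-1-yl)ethyl]-1,2-dioxan-3-yl]propanoate | COC(=O)[C@@H](C)[C@@H]1CC[C@](C)(CCC2=C(C)CCCC2(C)C)OO1 | intermediate
12 | Diacarperoxide B | COC(=O)[C@@H](C)[C@@H]1CC[C@](C)(CCC(=O)C(C)(C)CCCC(C)=O)OO1 | target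

**Step count**
Total steps: 9. Longest linear sequence: 7 (steps 1–4, 7–9).

**Three steps most likely to fail, with fallbacks**
- **Step 4** (asymmetric peroxidation with H2O2; amine N-oxidation, background SN2′, uncertain ee in the intramolecular mode). Fallback: install the C3–O bond by C–H oxygenation instead of substitution. Wittig reaction of 2 with Ph3P=C(CH3)CO2Me gives the tiglate, Schenck ene reaction with singlet oxygen gives racemic 6, and the hydroperoxide is resolved by horseradish-peroxidase kinetic resolution (or the ene reaction is run on a chiral oxazolidine tiglic amide).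
- **Step 7** (alkynylstannane addition to a peroxycarbenium ion is unprecedented; cation fragmentation or poor cis selectivity are possible). Fallback: reverse the bond order. Add the lithium/cerium acetylide of 8 to the C6 ketone of 5, convert the tertiary propargylic alcohol to the hydroperoxide (H2O2, cat. H2SO4), and close the ring by the amine-catalysed SN2′ attack at C3, relying on the axial preference of the alkynyl group for the cis ring; the C6 epimers would then need separation.
- **Step 8** (C2 diastereoselectivity is only substrate-controlled, and the C7=C8 alkene formed after the first H2 transfer is hindered). Fallback: set C2 in the C–C bond-forming event rather than by reduction, by adding a chiral N-propionyl thiazolidinethione titanium enolate to a C3 peroxy-acetal (from 2 and H2O2) to fix C2/C3 anti together. If only the alkene reduction stalls, ozonise first and reduce the less hindered ynone.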